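**Retrosynthetic overview**

1. Ring code: A = benzene ring of the chromene, B = pyran, C = cyclopentane, D = cyclobutane, E = catechol ring. At the end, fluoride frees the catechol. Just before that, an ionic hydrogenation erases a temporary silyloxy group from the benzylic CH2 carbon of ring C.
2. The key disconnection copies the presumed biosynthesis. It is a retro-[2+2] of ring D across its bonds (ring A)CH–CH(ring C) and ArCH–CMe2, leading to a flat (E)-stilbene whose ring A carries an ortho (S)-CH(OTBS)–CH=CMe2 arm (an oxidised prenyl group). In the forward direction one photochemical step makes two C–C bonds, rings C and D, and three stereocentres.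
3. Enabling feature: the styryl carbon and the arm sit on neighbouring atoms of ring A, so ArCH=CH–C(A)–C(A)–CH(O)–CH=CMe2 is a 1,6-diene set up for five-ring and then four-ring closure. C4 of ring B and the arm flank the styryl group and twist its alkene out of the plane of ring A toward the arm. The para oxygen of ring E stabilises the radical at ArCH, and the Z-methyl of the CMe2 terminus relays the carbinol configuration by 1,3-allylic strain.
4. The stilbene comes from a Heck coupling of a bromo aldehyde with a protected vinylcatechol. The carbinol comes from a catalytic asymmetric alkenylzinc addition to the same formyl group, which is installed by a Vilsmeier–Haack reaction.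
5. Order of rings: A and E are bought, B is made by a propargyl Claisen cascade on 3-bromo-5-methoxyphenol, then C closes, and D closes last.

Key step: step 9

Assumption: the sense of induction known for (2S)-(−)-3-exo-morpholinoisoborneol with aryl aldehydes (Si-face attack) is taken to hold for the hindered stilbene aldehyde of step 7. If it does not, the mirror-image ligand is used.

**Step 1**
Reactants: 1 3,4-dihydroxybenzaldehyde
Product: 2 3,4-bis(tert-butyldimethylsilyloxy)benzaldehyde
Conditions: TBSCl, imidazole, DMF, 25 °C
Reagents that add atoms: tert-butyldimethylsilyl chloride (TBSCl), CC(C)(C)[Si](C)(C)Cl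
Why: Imidazole-promoted silyl ether formation caps both phenols with a group that should survive ylide, palladium, organozinc, light and mild Lewis acid and that falls to fluoride at the end.

**Step 2**
Reactants: 2 3,4-bis(tert-butyldimethylsilyloxy)benzaldehyde
Product: 3 3,4-bis(tert-butyldimethylsilyloxy)styrene
Conditions: Ph3PCH3Br, n-BuLi, THF, 0 °C; then 2, 0 to 25 °C
Reagents that add atoms: methyltriphenylphosphonium bromide, C[P+](c1ccccc1)(c1ccccc1)c1ccccc1.[Br-]
Why: Wittig methylenation of an aromatic aldehyde with the preformed non-stabilised ylide is reliable and leaves aryl silyl ethers untouched.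

**Step 3**
Reactants: 4 3-bromo-5-methoxyphenol; 5 3-chloro-3-methylbut-1-yne
Product: 6 1-bromo-3-methoxy-5-(2-methylbut-3-yn-2-yloxy)benzene
Conditions: CuCl2 (0.1 mol %), DBU, MeCN, 0 °C
Reagents that add atoms: none
Why: Copper-catalysed O-alkylation of a phenol with a tertiary propargylic chloride forms the hindered aryl 1,1-dimethylpropargyl ether without touching the aryl bromide.

**Step 4**
Reactants: 6 1-bromo-3-methoxy-5-(2-methylbut-3-yn-2-yloxy)benzene
Product: 9 5-bromo-7-methoxy-2,2-dimethyl-2H-chromene, via allenylphenol 7 (not isolated), via ortho-quinone methide 8 (not isolated)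
Conditions: PhNEt2, 185 °C
Reagents that add atoms: none
Why: Aromatic propargyl Claisen rearrangement, 1,5-hydrogen shift and oxa-6π electrocyclisation close ring B, and the [3,3] shift should go to the carbon between O and Br because the meta methoxy group steers it para to itself and the meta halogen steers it to its own side, so both effects point the same way.

**Step 5**
Reactants: 9 5-bromo-7-methoxy-2,2-dimethyl-2H-chromene
Product: 11 5-bromo-7-methoxy-2,2-dimethyl-2H-chromene-6-carbaldehyde, via aryl iminium chloride 10 (not isolated)
Conditions: POCl3, DMF, 0 to 70 °C; then aq NaOAc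
Reagents that add atoms: N,N-dimethylformamide, CN(C)C=O; water, O
Why: Vilsmeier–Haack formylation should attack the ring carbon para to the pyran oxygen and ortho to OMe, just as 1-bromo-3,5-dialkoxybenzenes are formylated next to bromine and not between the two oxygens, and the iminium salt is hydrolysed on work-up.

**Step 6**
Reactants: 11 5-bromo-7-methoxy-2,2-dimethyl-2H-chromene-6-carbaldehyde; 3 3,4-bis(tert-butyldimethylsilyloxy)styrene
Product: 12 5-[(E)-2-(3,4-bis(tert-butyldimethylsilyloxy)phenyl)ethenyl]-7-methoxy-2,2-dimethyl-2H-chromene-6-carbaldehyde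
Conditions: Pd2(dba)3 (2.5 mol %), [HP(t-Bu)3]BF4 (10 mol %), Cy2NMe, 1,4-dioxane, 90 °C
Reagents that add atoms: none
Why: A Mizoroki–Heck coupling with a bulky electron-rich phosphine tolerates the doubly ortho-substituted bromide, whose oxidative addition is helped by the ortho formyl group, and syn insertion followed by syn β-hydride elimination gives the (E)-stilbene.

**Step 7**
Reactants: 12 stilbene aldehyde; 13 2-methylprop-1-enylmagnesium bromide
Product: 15 (1S)-1-{5-[(E)-2-(3,4-bis(tert-butyldimethylsilyloxy)phenyl)ethenyl]-7-methoxy-2,2-dimethyl-2H-chromen-6-yl}-3-methylbut-2-en-1-ol, via zinc alkoxide 14 (not isolated)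
Conditions: 13, Zn(OMe)2, NaOMe, Et2O/THF, 25 °C, salts spun off; then 12, (2S)-(−)-3-exo-morpholinoisoborneol (10 mol %), toluene, 0 °C; pH 7 buffer
Reagents that add atoms: none
Why: This is an amino-alcohol-catalysed asymmetric addition of a salt-free dialkenylzinc to an aromatic aldehyde, in which the (2S)-ligand should deliver the alkenyl group to the Si face through the usual bimetallic zinc transition state and so set the (S)-carbinol centre, the only stereocentre of the route made by reagent control.

**Step 8**
Reactants: 15 (S)-allylic alcohol
Product: 16 tert-butyldimethylsilyl ether of 15 (S at the carbinol carbon; E-stilbene)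
Conditions: TBSOTf, 2,6-lutidine, CH2Cl2, −78 °C
Reagents that add atoms: tert-butyldimethylsilyl trifluoromethanesulfonate (TBSOTf), CC(C)(C)[Si](C)(C)OS(=O)(=O)C(F)(F)F
Why: Silyl triflate and lutidine at low temperature cap the acid-labile, doubly activated alcohol under non-acidic conditions without touching its configuration, and the bulky group reinforces the conformational bias used in step 9.

**Step 9**
Reactants: 16 tris-silylated (S)-stilbene
Product: 18 tris-silylated cycloadduct (rings C and D cis-fused; OTBS trans to CMe2; aryl exo; all four stereocentres S), via 1,4-biradical 17 (not isolated)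
Conditions: [Ir(dF(CF3)ppy)2(dtbbpy)]PF6 (2 mol %), degassed CH2Cl2/MeCN, 0.02 M, blue LEDs (450 nm), 25 °C
Reagents that add atoms: none
Why: Triplet energy transfer from the excited iridium sensitiser populates the twisted triplet of the aryl alkene (alkene geometry is lost there and does not matter), its carbon next to ring A adds to the CH terminus of the trisubstituted alkene to give 17 (a tertiary alkyl radical plus a benzylic radical stabilised by ring E), and after intersystem crossing the two radical centres combine to give 18; the closest known reaction type is the visible-light-sensitised intramolecular styrene–alkene [2+2] photocycloaddition of 1,6-dienes to bicyclo[3.2.0]heptanes, and the event mirrors the presumed biosynthetic stilbene–prenyl cycloaddition. Ring C closes first by 5-exo-trig attack (rule of five), and ring D closes last by collapse of the 1,4-biradical between the CMe2 and ArCH centres. The ring-fusion carbon next to the carbinol is set by 1,3-allylic strain, because the Z-methyl forces the carbinol C–H to eclipse the alkene, which fixes the alkene face turned toward the stilbene and places the silyloxy group trans to the CMe2 carbon. The benzylic ring-fusion carbon follows because only the cis-1,4-biradical can close while the trans one falls back to 16, and the ArCH carbon takes the exo orientation, trans to ring A, to avoid the concave face. The step needs the stilbene alkene rather than the ring B alkene to react, and straight rather than crossed addition; this is secured by the 1,6-diene spacing, by the two ortho neighbours that point the p-orbital of the stilbene carbon at the isobutenyl CH, and by ring B, which holds its own alkene coplanar with ring A so that its p-orbitals cannot reach the stilbene carbon. Oxygen is excluded to protect the triplet state and the electron-rich alkenes.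

**Step 10**
Reactants: 18 tris-silylated cycloadduct
Product: 20 bis(tert-butyldimethylsilyl) ether of the target, via benzylic cation 19 (not isolated)
Conditions: Et3SiH (5 equiv), TMSOTf (20 mol %), 2,6-di-tert-butyl-4-methylpyridine (30 mol %), CH2Cl2, −78 °C
Reagents that add atoms: none
Why: In this ionic hydrogenation the cation, stabilised by the ortho methoxy and para alkoxy groups, should form already at −78 °C and be trapped by excess silane faster than it can cleave ring D (ring expansion would give a bridged secondary cation and fragmentation an unstabilised tertiary one), while the hindered pyridine keeps the medium free of protons so that the ring B alkene survives and no stereocentre is touched.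

**Step 11**
Reactants: 20 bis(tert-butyldimethylsilyl) ether of the target
Product: 21 target CNP0207533.1
Conditions: Bu4NF, AcOH, THF, 0 °C, argon
Reagents that add atoms: none
Why: Buffered fluoride cleaves the two aryl silyl ethers under nearly neutral conditions, so the catechol is never exposed as its air-sensitive dianion and the chromene, the methyl ether and the three stereocentres stay untouched.

**Compound list**

1 | 3,4-dihydroxybenzaldehyde | O=Cc1ccc(O)c(O)c1 | starting material
2 | 3,4-bis(tert-butyldimethylsilyloxy)benzaldehyde | O=Cc1ccc(O[Si](C)(C)C(C)(C)C)c(O[Si](C)(C)C(C)(C)C)c1 | intermediate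
3 | 3,4-bis(tert-butyldimethylsilyloxy)styrene | C=Cc1ccc(O[Si](C)(C)C(C)(C)C)c(O[Si](C)(C)C(C)(C)C)c1 | intermediate
4 | 3-bromo-5-methoxyphenol | COc1cc(O)cc(Br)c1 | starting material
5 | 3-chloro-3-methylbut-1-yne | C#CC(C)(C)Cl | starting material
6 | 1-bromo-3-methoxy-5-(2-methylbut-3-yn-2-yloxy)benzene | COc1cc(Br)cc(OC(C)(C)C#C)c1 | intermediate
7 | 3-bromo-5-methoxy-2-(3-methylbuta-1,2-dienyl)phenol (not isolated) | COc1cc(O)c(C=C=C(C)C)c(Br)c1 | intermediate
8 | (6E)-5-bromo-3-methoxy-6-(3-methylbut-2-enylidene)cyclohexa-2,4-dien-1-one (not isolated) | O=C1C=C(OC)C=C(Br)/C1=C/C=C(C)C | intermediate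
9 | 5-bromo-7-methoxy-2,2-dimethyl-2H-chromene | COc1cc(Br)c2C=CC(C)(C)Oc2c1 | intermediate
10 | (5-bromo-7-methoxy-2,2-dimethyl-2H-chromen-6-yl)methylidene-dimethyliminium chloride (not isolated) | COc1cc2OC(C)(C)C=Cc2c(Br)c1C=[N+](C)C.[Cl-] | intermediate
11 | 5-bromo-7-methoxy-2,2-dimethyl-2H-chromene-6-carbaldehyde | COc1cc2OC(C)(C)C=Cc2c(Br)c1C=O | intermediate
12 | 5-[(E)-2-(3,4-bis(tert-butyldimethylsilyloxy)phenyl)ethenyl]-7-methoxy-2,2-dimethyl-2H-chromene-6-carbaldehyde | COc1cc2OC(C)(C)C=Cc2c(/C=C/c2ccc(O[Si](C)(C)C(C)(C)C)c(O[Si](C)(C)C(C)(C)C)c2)c1C=O | intermediate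
13 | 2-methylprop-1-enylmagnesium bromide | CC(C)=C[Mg]Br | starting material
14 | (2-methylprop-1-enyl)zinc alkoxide of 15, S at the carbinol carbon (not isolated) | COc1cc2OC(C)(C)C=Cc2c(/C=C/c2ccc(O[Si](C)(C)C(C)(C)C)c(O[Si](C)(C)C(C)(C)C)c2)c1[C@@H](O[Zn]C=C(C)C)C=C(C)C | intermediate
15 | (1S)-1-{5-[(E)-2-(3,4-bis(tert-butyldimethylsilyloxy)phenyl)ethenyl]-7-methoxy-2,2-dimethyl-2H-chromen-6-yl}-3-methylbut-2-en-1-ol | COc1cc2OC(C)(C)C=Cc2c(/C=C/c2ccc(O[Si](C)(C)C(C)(C)C)c(O[Si](C)(C)C(C)(C)C)c2)c1[C@@H](O)C=C(C)C | intermediate
16 | tert-butyldimethylsilyl ether of 15, S at the carbinol carbon, E-stilbene | COc1cc2OC(C)(C)C=Cc2c(/C=C/c2ccc(O[Si](C)(C)C(C)(C)C)c(O[Si](C)(C)C(C)(C)C)c2)c1[C@@H](O[Si](C)(C)C(C)(C)C)C=C(C)C | intermediate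
17 | 1,4-biradical with ring C closed; CMe2 radical and ArCH radical on neighbouring ring C carbons, cis to each other and trans to OTBS (not isolated) | COc1cc2c(c3c1[C@@H](O[Si](C)(C)C(C)(C)C)[C@H]([C](C)C)[C@@H]3[CH]c1ccc(O[Si](C)(C)C(C)(C)C)c(O[Si](C)(C)C(C)(C)C)c1)C=CC(C)(C)O2 | intermediate
18 | tris-silylated cycloadduct; rings C and D cis-fused; benzylic C–OTBS S and trans to CMe2; ring-fusion CH next to it S; benzylic ring-fusion CH S; ArCH S with the aryl group exo | COc1cc2c(c3c1[C@@H](O[Si](C)(C)C(C)(C)C)[C@H]1[C@@H]3[C@H](c3ccc(O[Si](C)(C)C(C)(C)C)c(O[Si](C)(C)C(C)(C)C)c3)C1(C)C)C=CC(C)(C)O2 | intermediate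
19 | benzylic cation of ring C derived from 18 (not isolated) | COc1cc2c(c3c1[CH+][C@H]1[C@@H]3[C@H](c3ccc(O[Si](C)(C)C(C)(C)C)c(O[Si](C)(C)C(C)(C)C)c3)C1(C)C)C=CC(C)(C)O2 | intermediate
20 | bis(tert-butyldimethylsilyl) ether of the target; ring-fusion CH next to CH2 S; benzylic ring-fusion CH R; ArCH S | COc1cc2c(c3c1C[C@H]1[C@@H]3[C@H](c3ccc(O[Si](C)(C)C(C)(C)C)c(O[Si](C)(C)C(C)(C)C)c3)C1(C)C)C=CC(C)(C)O2 | intermediate
21 | CNP0207533.1; methoxy-dimethylchromene whose ring A is fused to ring C, cis-fused to the gem-dimethylcyclobutane ring D that bears an exo 3,4-dihydroxyphenyl group; ring-fusion CH next to CH2 S; benzylic ring-fusion CH R; ArCH S | COc1cc2c(c3c1C[C@H]1[C@@H]3[C@H](c3ccc(O)c(O)c3)C1(C)C)C=CC(C)(C)O2 | target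

**Step count**

Total step count: 11. Longest linear sequence: 9 (steps 3 to 11, from 3-bromo-5-methoxyphenol).

**Steps most likely to fail**

**Step 9.**
- Risk: relaxation of the twisted triplet by bond rotation may outrun the 5-exo attack. The biradical may also disproportionate by hydrogen transfer from a methyl group instead of closing.
- Fallback: leave photochemistry and use the thermal formal [2+2] cycloaddition that is known for ortho-prenylated 4-hydroxystilbenes and depends on a free para-hydroxy group.
- Setting out from 16, only the two aryl silyl ethers are cleaved (LiOAc cat., DMF/H2O, 40 °C) to give the free catechol stilbene F1.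
- F1 is heated in degassed o-xylene at about 180 °C (microwave). The same 1,3-allylic strain should govern the alkene face, and the product should be the catechol cycloadduct F2.
- Resilylation of F2 (TBSCl, imidazole, DMF) comes back to the route at 18.

**Step 10.**
- Risk: heterolytic cleavage of the strained ring D bond next to the cationic centre, or protonation of the ring B alkene followed by hydride capture.
- Fallback: replace the cationic C–O cleavage by a radical one (Barton–McCombie deoxygenation).
- Setting out from 15, the unprotected alcohol is irradiated under the conditions of step 9 to give the cycloadduct alcohol F3.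
- F3 is converted (KHMDS, CS2, MeI, THF, −78 °C) into the S-methyl xanthate F4.
- F4 is reduced with concentrated Bu3SnH and Et3B/air in toluene at 0 to 25 °C. Hydrogen transfer to the benzylic radical should then outrun the opening of the cyclobutylcarbinyl radical. This comes back to the route at 20.

**Step 7.**
- Risk: slow catalysed addition to the doubly ortho-substituted aldehyde, or chelation of zinc by the methoxy group, may let unselective background addition erode the enantiomeric purity.
- Fallback: move the stereodefining event from C–C bond formation to C=O reduction.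
- Setting out from 12, direct addition of 13 (THF, −78 °C) gives the racemic allylic alcohol F5, and MnO2 in CH2Cl2 gives the aryl isobutenyl ketone F6.
- A Corey–Bakshi–Shibata reduction follows: (R)-1-methyl-3,3-diphenyl-tetrahydropyrrolo[1,2-c][1,3,2]oxazaborole (10 mol %), catecholborane, toluene, −78 °C. With the twisted, doubly ortho-substituted aryl group acting as the large substituent, it should give the (S)-alcohol and come back to the route at 15.

**Further compounds**

F1 | step 9 | (S)-silyl ether stilbene with free catechol | COc1cc2OC(C)(C)C=Cc2c(/C=C/c2ccc(O)c(O)c2)c1[C@@H](O[Si](C)(C)C(C)(C)C)C=C(C)C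
F2 | step 9 | cycloadduct with free catechol and benzylic OTBS | COc1cc2c(c3c1[C@@H](O[Si](C)(C)C(C)(C)C)[C@H]1[C@@H]3[C@H](c3ccc(O)c(O)c3)C1(C)C)C=CC(C)(C)O2
F3 | step 10 | cycloadduct with free benzylic alcohol and silylated catechol | COc1cc2c(c3c1[C@@H](O)[C@H]1[C@@H]3[C@H](c3ccc(O[Si](C)(C)C(C)(C)C)c(O[Si](C)(C)C(C)(C)C)c3)C1(C)C)C=CC(C)(C)O2
F4 | step 10 | S-methyl xanthate of F3 | COc1cc2c(c3c1[C@@H](OC(=S)SC)[C@H]1[C@@H]3[C@H](c3ccc(O[Si](C)(C)C(C)(C)C)c(O[Si](C)(C)C(C)(C)C)c3)C1(C)C)C=CC(C)(C)O2
F5 | step 7 | racemic allylic alcohol | COc1cc2OC(C)(C)C=Cc2c(/C=C/c2ccc(O[Si](C)(C)C(C)(C)C)c(O[Si](C)(C)C(C)(C)C)c2)c1C(O)C=C(C)C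
F6 | step 7 | aryl isobutenyl ketone | COc1cc2OC(C)(C)C=Cc2c(/C=C/c2ccc(O[Si](C)(C)C(C)(C)C)c(O[Si](C)(C)C(C)(C)C)c2)c1C(=O)C=C(C)C
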